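The constants of this system were out of my sight, so I began with the two that the earlier runs could yield.

| flask | Z | remark | time |
|---|---|---|---|
| amber | 0.075 M | run made earlier |  |
| red | 0.95 M | run made earlier |  |
| alder | 1.5 M |  | 12 min |
| elm | 0.12 M |  | 12 min |
| ash | 0.25 M |  | 12 min |
| cedar | 0.40 M |  | 12 min |

- amber (time / min: L / %): 1.00: 15.8; 3.00: 26.1; 6.00: 27.6; 8.00: 27.6; 12.0: 21.0
- red (time / min: L / %): 1.00: 10.6; 2.00: 12.3; 3.00: 13.2; 6.00: 10.1; 12.0: 6.6

(standard deviation of a reading: 1 percentage point)

1. the flasks put in order of amount of L, in percent of the Z charged, best first, at 12 min (alder / elm / ash / cedar)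
2. the amount of L, in percent of the Z charged of the flask you put first, at 12 min
3. the amount of L, in percent of the Z charged of the flask you put last, at 12 min

- the numbers in the tables scatter by 1 percentage point (one standard deviation)

The bench rule for a ring is to dilute: closure takes one Z, while a loss that joins two Z goes with the square of the concentration, so the yield should go as one over the charge. I applied it honestly to the amounts at 12 min. From the red run to the amber run the charge drops by a factor of 12.7, yet L rises from 6.6% to 21.0%, a factor of 3.18, which is less than the rule asks. So the rule stops working somewhere between these charges.

I therefore took the amount at that time as a dilute value divided by one plus the charge over a crossover concentration 0.326 M, the charge of Z at which the two terms of that denominator are equal. It is a fitted figure of my curve, drawn through two amounts read after the peak of each run, and it does not show that any two rates are equal at that charge. The same two readings give a dilute value of 25.8%, and both figures carry the scatter of 1 percentage point. The amber run stands at 0.230 of the crossover, the red run at 2.91. My curve falls steadily with the charge, and it gives 18.9% for elm and 4.61% for alder.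

The forecast, by its own fit, put elm > ash > cedar > alder, with 18.5% (16.5% to 20.5%) for the first flask and 5% (3.8% to 6.2%) for the last, and it concluded: “Lowest concentration is best.”

The flasks came out elm > ash > cedar > alder, with elm at 17.5% and alder at 3.40%.

    Z ⇌ L (K = 0.910, k = 0.200 min⁻¹)
    2 Z → D (k = 0.380 M⁻¹ min⁻¹)
    Z + D → E (k = 0.110 M⁻¹ min⁻¹)
    L → G (k = 0.110 min⁻¹)
    Z + L → X (k = 0.220 M⁻¹ min⁻¹)

Elm stands at 0.368 of the crossover and alder at 4.60, on opposite sides of the border. In a simulated run of alder without the passing of two Z into D, L rises from 3.40% to 11.2%, the largest single effect tried there . For a neighbour like elm but charged with 0.048 M of Z, the curve gives 22.5%, and that flask held 21.9%.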